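Count two nucleophiles for each electrophile, and your hunch that 2.00 equivalents make autumn a comfortable excess goes: in autumn the two charges then fall in step.

common to all: electrophile 0.020 M

|  | nucleophile | remark | time |
|---|---|---|---|
| west | 0.021 M | run made earlier |  |
| north-east | 0.096 M | run made earlier |  |
| autumn | 0.0400 M |  | 40 min |
| winter | 0.0800 M |  | 40 min |
| dawn | 0.160 M |  | 40 min |

| run | time / min | electrophile / % | target / % |
|---|---|---|---|
| west | 2.50 | 91.4 | 9.2 |
| west | 4.00 | 86.5 | 12.9 |
| west | 6.00 | 81.8 | 18.1 |
| west | 10.0 | 74.7 | 24.4 |
| west | 15.0 | 67.9 | 30.7 |
| west | 30.0 | 57.4 | 39.9 |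
| north-east | 5.00 | 45.1 | 54.6 |
| north-east | 10.0 | 23.6 | 75.1 |
| north-east | 15.0 | 12.6 | 84.2 |
| north-east | 20.0 | 6.9 | 88.4 |
| north-east | 25.0 | 4.0 | 89.9 |
| north-east | 30.0 | 2.1 | 90.1 |

(each reading ± 0.3 percentage points)

- steps under discussion: target -> over-reaction product; nucleophile + acid set free <-> protonated nucleophile; electrophile + nucleophile <-> acid set free + target

1. part of the electrophile that has reacted at the end, autumn
2. part of the electrophile that has reacted at the end, winter
3. part of the electrophile that has reacted at the end, dawn
4. what raising the concentration of nucleophile from its lowest to its highest value here does to the part of the electrophile that has reacted (changes below 5 percentage points count as none) (it falls / no change / it rises)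

Here is the quick number. The west electrophile reading is still 57.4% at 30.0 min, so we suppose one nucleophile makes the target and a second takes up the acid set free. Integrating rate = k × electrophile × free nucleophile in closed form, we find that the logarithm of the ratio free nucleophile to electrophile runs in a straight line with time, upward or downward by the sign of its slope. Its slope is k × (nucleophile charged minus two electrophile charges).

This count gives 0.0316 M⁻¹ s⁻¹ from north-east at 10.0 min and 0.0325 M⁻¹ s⁻¹ from west at 30.0 min. Counting one nucleophile, the same readings give 0.0279 M⁻¹ s⁻¹ and 0.0193 M⁻¹ s⁻¹, which do not meet. We therefore keep the mean 0.0321 M⁻¹ s⁻¹ as the two-for-one constant, a second-order rate constant read from the readings.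

In autumn the slope vanishes, and one over the fraction of electrophile left rises by two × k × electrophile charged × time. We reckon 75.5% reacted in autumn, 97.6% in winter and >99.9% in dawn, so the part reacted rises.

The forecast gives 75.5% (72% to 78%), 97.7% and 99.9%, says it rises, and holds that “Each electrophile reacted uses two nucleophiles”.

The flask gives 75.4%, 97.6% and >99.9%, and it rises by 25 percentage points.

    target → over-reaction product (k = 5.70 × 10⁻⁵ s⁻¹)
    nucleophile + acid set free ⇌ protonated nucleophile, settled at all times (K = 67000 M⁻¹)
    electrophile + nucleophile ⇌ acid set free + target (K = 1.90, k = 0.0320 M⁻¹ s⁻¹)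

At 40.0 min autumn still holds 25% of its electrophile and 25% of its nucleophile, the two in step. The constant put to autumn at 20.0 min leaves 39.4% electrophile, and the flask then holds 39.4%.

For the neighbour of autumn charged with 0.10 M nucleophile, the same constant leaves 0.596% electrophile at 40 min. The computed neighbour has 0.60% left, 99.4% reacted.

The numbers in the tables come from a simulation with made-up constants.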